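**Plan**
Retrosynthesis: cut the aryl ether at C11–O, take the 2,3-diol back to a Δ1-3-ketone, then cut C3–C4 and C5–C10 together. These two bonds flank C4–C5 and lie 1,4 across ring A, so ring A is the retron of a [4+2] between a C10=C1–C2=C3 diene and a C4=C5 alkene; ring B (C5–C6–C7=C8–C9–C10) is the four-atom tether with its cis C7=C8 bond.
Helpers: a formyl group on C4 activates the dienophile and later becomes the second C4 methyl; a naphthylmethyl enol ether oxygen on C3 activates the diene and later becomes the C3 carbonyl.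
Forward: a linear polyene is built by two Wittig olefinations, allylation, a Still–Wittig [2,3] shift and cross-metathesis; one intramolecular Diels–Alder reaction then closes rings A and B; CHO→CH3, aryl ether formation and ring-A redox adjustment finish the route.
Stereochemistry: one carbinol (C7) is set by catalysis and transferred to C9 by the [2,3] shift; C9 directs C5 and C10 in the cycloaddition; C2 and C3 follow from attack anti to the axial methyls on C4 and C10.

Key step: step 9

Remark: locants C1–C15 are the drimane locants of the target (ring A: C1–C5, C10; ring B: C5–C10; C11 = CH2O on C9; C12 = methyl on C8; C15 = methyl on C10). The target is (2S,3S,5S,9R,10R).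
Assumption: the (S)-BINOL/Ti(OiPr)4 catalyst transfers allyl to the Si face of enal 8, as it does with benzaldehyde and cinnamaldehyde; if the sense were opposite, (R)-BINOL would be used.

Step 1
Reactants: 1 methyl propiolate; 2 naphthalen-2-ylmethanol
Product: 3 methyl (E)-3-(naphthalen-2-ylmethoxy)acrylate
Conditions: DABCO (10 mol%), CH2Cl2, 0 °C to rt
Reagents that add atoms: none
Why: Amine-catalysed oxa-Michael addition of the alcohol to the propiolate should give the (E)-β-alkoxyacrylate; no stereocenter is formed.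

Step 2
Reactants: 3 methyl (E)-3-(naphthalen-2-ylmethoxy)acrylate
Product: 4 (E)-3-(naphthalen-2-ylmethoxy)prop-2-en-1-ol
Conditions: i-Bu2AlH (2.2 equiv), CH2Cl2, −78 °C; aq. KNa tartrate
Reagents that add atoms: none
Why: Hydride 1,2-reduction of the ester to the allylic alcohol should leave the enol ether intact under a non-acidic work-up.

Step 3
Reactants: 4 (E)-3-(naphthalen-2-ylmethoxy)prop-2-en-1-ol; 5 2-(triphenylphosphoranylidene)propanal
Product: 7 (2E,4E)-2-methyl-5-(naphthalen-2-ylmethoxy)penta-2,4-dienal, via (E)-3-(naphthalen-2-ylmethoxy)acrolein 6 (not isolated)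
Conditions: MnO2 (10 equiv), 5 (1.2 equiv), toluene, 80 °C
Reagents that add atoms: none
Why: Tandem MnO2 allylic oxidation and Wittig olefination; the stabilised formyl ylide should give the (E)-trisubstituted enal (C10=C1 with C9 trans to C2).

Step 4
Reactants: 7 (2E,4E)-2-methyl-5-(naphthalen-2-ylmethoxy)penta-2,4-dienal; 5 2-(triphenylphosphoranylidene)propanal
Product: 8 (2E,4E,6E)-2,4-dimethyl-7-(naphthalen-2-ylmethoxy)hepta-2,4,6-trienal
Conditions: 5 (1.5 equiv), toluene, 100 °C
Reagents that add atoms: none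
Why: A second Wittig olefination with the same stabilised ylide should add the C7–C8 unit with E geometry.

Step 5
Reactants: 8 (2E,4E,6E)-2,4-dimethyl-7-(naphthalen-2-ylmethoxy)hepta-2,4,6-trienal
Product: 9 (4S,5E,7E,9E)-5,7-dimethyl-10-(naphthalen-2-ylmethoxy)deca-1,5,7,9-tetraen-4-ol
Conditions: allylSnBu3 (1.5 equiv), (S)-BINOL (20 mol%), Ti(OiPr)4 (10 mol%), 4 Å MS, CH2Cl2, −20 °C; aq. NaHCO3
Reagents that add atoms: allyltributylstannane, C=CC[Sn](CCCC)(CCCC)CCCC
Why: Keck asymmetric allylation; the BINOL–titanium complex should deliver allyl to the Si face and set the (S)-carbinol at C7, the only stereocenter set by catalysis.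

Step 6
Reactants: 9 (4S,5E,7E,9E)-5,7-dimethyl-10-(naphthalen-2-ylmethoxy)deca-1,5,7,9-tetraen-4-ol
Product: 10 tributylstannylmethyl ether of 9 (C7–O–CH2SnBu3, S at C7)
Conditions: NaH, Bu3SnCH2I, THF–DMF, 0 °C to rt
Reagents that add atoms: (iodomethyl)tributylstannane, IC[Sn](CCCC)(CCCC)CCCC
Why: Williamson O-alkylation of the sodium alkoxide; alkylation at 0 °C should outpace anionic oxy-Cope rearrangement of this 1,5-dien-3-olate.

Step 7
Reactants: 10 tributylstannylmethyl ether of 9
Product: 11 (2R,3Z)-2-[(2E,4E)-5-(naphthalen-2-ylmethoxy)penta-2,4-dien-2-yl]-3-methylhepta-3,6-dien-1-ol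
Conditions: n-BuLi (1.1 equiv), THF, −78 °C; H2O
Reagents that add atoms: none
Why: Tin–lithium exchange then Still–Wittig [2,3]-sigmatropic rearrangement; suprafacial transfer from (S)-C7 through an envelope transition state with the allyl group pseudo-axial (avoiding A(1,2) strain with the C8 methyl) should give (R)-C9, the Z C7=C8 bond and the C11 hydroxymethyl group.

Step 8
Reactants: 11 (2R,3Z)-2-[(2E,4E)-5-(naphthalen-2-ylmethoxy)penta-2,4-dien-2-yl]-3-methylhepta-3,6-dien-1-ol; 12 methacrolein
Product: 13 (2E,5Z,7R,8E,10E)-7-(hydroxymethyl)-2,6,8-trimethyl-11-(naphthalen-2-ylmethoxy)undeca-2,5,8,10-tetraenal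
Conditions: second-generation Hoveyda–Grubbs catalyst (5 mol%), 12 (5 equiv), CH2Cl2, 40 °C
Reagents that add atoms: none
Why: Olefin cross-metathesis of the terminal vinyl group with methacrolein should give the (E)-2-methyl enal; the trisubstituted and enol-ether alkenes are much slower partners.

Step 9
Reactants: 13 (2E,5Z,7R,8E,10E)-7-(hydroxymethyl)-2,6,8-trimethyl-11-(naphthalen-2-ylmethoxy)undeca-2,5,8,10-tetraenal
Product: 14 (3S,4R,5S,9R,10R)-11-hydroxy-3-(naphthalen-2-ylmethoxy)drima-1,7-dien-13-al (trans-decalin; CHO on C4 and O on C3 cis to H-5; C11 cis to the C10 methyl)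
Conditions: Me2AlCl (2.2 equiv), CH2Cl2, −78 to −30 °C; aq. KNa tartrate
Reagents that add atoms: none
Why: Me2AlCl binds the formyl oxygen and a concerted, asynchronous [4+2] cycloaddition joins C3 to C4 and C5 to C10 in one step; the closest known reaction type is the Lewis-acid-promoted intramolecular Diels–Alder reaction of terminally activated 1,7,9-decatrienals and trienoates to trans-decalins. Ring A is closed as the new cyclohexene by the cycloaddition itself, and ring B by the C5–C10 bond through the four-atom C6–C7=C8–C9 tether (fused mode, cis alkene inside the tether). The formyl group should sit endo and the tether exo, so H-5 and the C10 methyl end up trans; C4 (CHO cis to H-5) follows from the E enal and C3 (OR cis to C9) from the E enol ether, and both are erased later. C9 fixes the diene face: the C5–C10 bond should form anti to the CH2O substituent, which is pseudo-equatorial on the half-chair of ring B with H-9 inside, and this places C11 cis to the C10 methyl as in the target. The step needs facial and endo selectivity; the matched polarity (donor oxygen on C3, acceptor on C4) and the tether allow only this regiochemistry and let the reaction run cold, where the inside methyl on C10 cannot divert the diene into 1,5-hydrogen shifts.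

Step 10
Reactants: 14 (3S,4R,5S,9R,10R)-11-hydroxy-3-(naphthalen-2-ylmethoxy)drima-1,7-dien-13-al
Product: 15 (3S,5S,9R,10R)-3-(naphthalen-2-ylmethoxy)drima-1,7-dien-11-ol
Conditions: N2H4·H2O, KOH, diethylene glycol, 130 °C then 200 °C
Reagents that add atoms: none
Why: Wolff–Kishner reduction (Huang–Minlon variant) of the non-enolisable aldehyde should give the second C4 methyl, removing the activating group and the C4 stereocenter; ethers and isolated alkenes are inert to the base.

Step 11
Reactants: 15 (3S,5S,9R,10R)-3-(naphthalen-2-ylmethoxy)drima-1,7-dien-11-ol; 16 umbelliferone (7-hydroxycoumarin)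
Product: 17 7-{[(3S,5S,9R,10R)-3-(naphthalen-2-ylmethoxy)drima-1,7-dien-11-yl]oxy}coumarin
Conditions: PPh3, DIAD, THF, 0 to 50 °C
Reagents that add atoms: none
Why: Mitsunobu etherification of the only free hydroxyl (primary C11) with the acidic phenol; no stereocenter is touched.

Step 12
Reactants: 17 7-{[(3S,5S,9R,10R)-3-(naphthalen-2-ylmethoxy)drima-1,7-dien-11-yl]oxy}coumarin
Product: 18 7-{[(3S,5S,9R,10R)-3-hydroxydrima-1,7-dien-11-yl]oxy}coumarin
Conditions: DDQ (1.5 equiv), CH2Cl2–pH 7 buffer, 0 °C to rt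
Reagents that add atoms: none
Why: Oxidative cleavage of the naphthylmethyl ether by DDQ (hydride abstraction, hemiacetal collapse) should free the allylic alcohol; the coumarin aryl ether and the alkenes are not affected.

Step 13
Reactants: 18 7-{[(3S,5S,9R,10R)-3-hydroxydrima-1,7-dien-11-yl]oxy}coumarin
Product: 19 7-{[(5S,9R,10R)-3-oxodrima-1,7-dien-11-yl]oxy}coumarin
Conditions: Dess–Martin periodinane, CH2Cl2, rt
Reagents that add atoms: none
Why: Dess–Martin oxidation of the allylic alcohol should give the Δ1-3-ketone and erase the C3 configuration left by the cycloaddition.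

Step 14
Reactants: 19 7-{[(5S,9R,10R)-3-oxodrima-1,7-dien-11-yl]oxy}coumarin
Product: 22 7-{[(2S,5S,9R,10R)-2-hydroxy-3-oxodrim-7-en-11-yl]oxy}coumarin, via triethylsilyl enol ether 20 (not isolated), via 2-triethylsilyloxy ketone 21 (not isolated)
Conditions: Et3SiH, RhCl(PPh3)3 (2 mol%), THF, 50 °C; then m-CPBA (1.05 equiv), CH2Cl2, −20 °C; then aq. HCl (cat.), THF, 0 °C
Reagents that add atoms: m-CPBA, OOC(=O)c1cccc(Cl)c1; triethylsilane, CC[SiH](CC)CC (silicon stays only in 20 and 21)
Why: Rhodium-catalysed 1,4-hydrosilylation should give the C2=C3 silyl enol ether regiospecifically, and Rubottom oxidation on the face opposite the axial C4 and C10 methyls should set the equatorial C2–O bond faster than the Δ7 alkene reacts; acid then cleaves the silyl ether.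

Step 15
Reactants: 22 7-{[(2S,5S,9R,10R)-2-hydroxy-3-oxodrim-7-en-11-yl]oxy}coumarin
Product: 23 7-{[(2S,3S,5S,9R,10R)-2,3-dihydroxydrim-7-en-11-yl]oxy}coumarin (CNP0124364.1)
Conditions: NaBH4, MeOH–CH2Cl2, −20 °C
Reagents that add atoms: none
Why: Borohydride reduction of the 4,4-dimethyl-3-ketone; hydride should add from the face opposite the axial C4 and C10 methyls and give the equatorial 3-OH trans to the 2-OH, the coumarin surviving at low temperature.

**Compound list**
1 | methyl propiolate | C#CC(=O)OC | starting material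
2 | naphthalen-2-ylmethanol | OCc1ccc2ccccc2c1 | starting material
3 | methyl (E)-3-(naphthalen-2-ylmethoxy)acrylate | COC(=O)/C=C/OCc1ccc2ccccc2c1 | intermediate
4 | (E)-3-(naphthalen-2-ylmethoxy)prop-2-en-1-ol | OC/C=C/OCc1ccc2ccccc2c1 | intermediate
5 | 2-(triphenylphosphoranylidene)propanal | CC(C=O)=P(c1ccccc1)(c1ccccc1)c1ccccc1 | starting material
6 | (E)-3-(naphthalen-2-ylmethoxy)acrolein | O=C/C=C/OCc1ccc2ccccc2c1 | intermediate
7 | (2E,4E)-2-methyl-5-(naphthalen-2-ylmethoxy)penta-2,4-dienal | O=C/C(C)=C/C=C/OCc1ccc2ccccc2c1 | intermediate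
8 | (2E,4E,6E)-2,4-dimethyl-7-(naphthalen-2-ylmethoxy)hepta-2,4,6-trienal | O=C/C(C)=C/C(C)=C/C=C/OCc1ccc2ccccc2c1 | intermediate
9 | (4S,5E,7E,9E)-5,7-dimethyl-10-(naphthalen-2-ylmethoxy)deca-1,5,7,9-tetraen-4-ol | C=CC[C@H](O)/C(C)=C/C(C)=C/C=C/OCc1ccc2ccccc2c1 | intermediate
10 | tributylstannylmethyl ether of 9 | C=CC[C@H](OC[Sn](CCCC)(CCCC)CCCC)/C(C)=C/C(C)=C/C=C/OCc1ccc2ccccc2c1 | intermediate
11 | (2R,3Z)-2-[(2E,4E)-5-(naphthalen-2-ylmethoxy)penta-2,4-dien-2-yl]-3-methylhepta-3,6-dien-1-ol | C=CC/C=C(C)\[C@@H](CO)/C(C)=C/C=C/OCc1ccc2ccccc2c1 | intermediate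
12 | methacrolein | CC(=C)C=O | starting material
13 | (2E,5Z,7R,8E,10E)-7-(hydroxymethyl)-2,6,8-trimethyl-11-(naphthalen-2-ylmethoxy)undeca-2,5,8,10-tetraenal | O=C/C(C)=C/C/C=C(C)\[C@@H](CO)/C(C)=C/C=C/OCc1ccc2ccccc2c1 | intermediate
14 | (3S,4R,5S,9R,10R)-11-hydroxy-3-(naphthalen-2-ylmethoxy)drima-1,7-dien-13-al | CC1=CC[C@@H]2[C@@](C)(C=O)[C@@H](OCc3ccc4ccccc4c3)C=C[C@@]2(C)[C@@H]1CO | intermediate
15 | (3S,5S,9R,10R)-3-(naphthalen-2-ylmethoxy)drima-1,7-dien-11-ol | CC1=CC[C@@H]2C(C)(C)[C@@H](OCc3ccc4ccccc4c3)C=C[C@@]2(C)[C@@H]1CO | intermediate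
16 | umbelliferone | O=c1ccc2ccc(O)cc2o1 | starting material
17 | 7-{[(3S,5S,9R,10R)-3-(naphthalen-2-ylmethoxy)drima-1,7-dien-11-yl]oxy}coumarin | CC1=CC[C@@H]2C(C)(C)[C@@H](OCc3ccc4ccccc4c3)C=C[C@@]2(C)[C@@H]1COc1ccc2ccc(=O)oc2c1 | intermediate
18 | 7-{[(3S,5S,9R,10R)-3-hydroxydrima-1,7-dien-11-yl]oxy}coumarin | CC1=CC[C@@H]2C(C)(C)[C@@H](O)C=C[C@@]2(C)[C@@H]1COc1ccc2ccc(=O)oc2c1 | intermediate
19 | 7-{[(5S,9R,10R)-3-oxodrima-1,7-dien-11-yl]oxy}coumarin | CC1=CC[C@@H]2C(C)(C)C(=O)C=C[C@@]2(C)[C@@H]1COc1ccc2ccc(=O)oc2c1 | intermediate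
20 | triethylsilyl enol ether of the 3-ketone (C2=C3) | CC1=CC[C@@H]2C(C)(C)C(O[Si](CC)(CC)CC)=CC[C@@]2(C)[C@@H]1COc1ccc2ccc(=O)oc2c1 | intermediate
21 | (2S)-2-triethylsilyloxy-3-ketone | CC1=CC[C@@H]2C(C)(C)C(=O)[C@@H](O[Si](CC)(CC)CC)C[C@@]2(C)[C@@H]1COc1ccc2ccc(=O)oc2c1 | intermediate
22 | 7-{[(2S,5S,9R,10R)-2-hydroxy-3-oxodrim-7-en-11-yl]oxy}coumarin | CC1=CC[C@@H]2C(C)(C)C(=O)[C@@H](O)C[C@@]2(C)[C@@H]1COc1ccc2ccc(=O)oc2c1 | intermediate
23 | 7-{[(2S,3S,5S,9R,10R)-2,3-dihydroxydrim-7-en-11-yl]oxy}coumarin | CC1=CC[C@@H]2C(C)(C)[C@H](O)[C@@H](O)C[C@@]2(C)[C@@H]1COc1ccc2ccc(=O)oc2c1 | target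

Total step count: 15. Longest linear sequence: 15 steps (1 to 23).

**Steps most likely to fail**

Step 9. The C9 stereocenter may discriminate the diene faces only weakly (CH2O group pseudo-axial instead of pseudo-equatorial), the formyl group may approach exo (cis ring fusion), or the Lewis acid may ionise the dienyl ether. The fallback sets out from 13 and returns to 14. The primary alcohol is silylated (i-Pr3SiCl, imidazole) to the triisopropylsilyl ether of 13 F1. The cycloaddition of F1 is then run under reagent control with a catalytic chiral cationic oxazaborolidine (triflimide-activated o-tolyl-CBS, antipode matched to C9, CH2Cl2, −78 °C), a known way to impose face and endo selectivity on 2-substituted enals. This should give the triisopropylsilyl ether of 14 F2, and Bu4NF releases 14.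

Step 11. The SN2 displacement at the β-branched C11 oxyphosphonium may be slow, leading to elimination or recovered alcohol. The fallback sets out from 15 and returns to 17. Tf2O and 2,6-lutidine at −78 °C convert 15 into the primary triflate of 15 F3, which is displaced by caesium umbelliferonate (16, Cs2CO3, DMF, 0 °C to rt). This is a Williamson ether synthesis with the best leaving group in place of the redox condensation.

Step 5. Allyl transfer to the deactivated, acid-sensitive vinylogous ester aldehyde may be slow and weakly selective. The fallback sets out from 8 and returns to 9. AllylMgBr (THF, −78 °C) gives the racemic carbinol F4. Kinetic resolution with Burkholderia cepacia lipase and vinyl acetate should acylate the (R)-enantiomer to the (R)-acetate F5 and leave (S)-carbinol 9, separated by chromatography.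

Further compounds
F1 | step 9 | triisopropylsilyl ether of 13 | O=C/C(C)=C/C/C=C(C)\[C@@H](CO[Si](C(C)C)(C(C)C)C(C)C)/C(C)=C/C=C/OCc1ccc2ccccc2c1
F2 | step 9 | triisopropylsilyl ether of 14 | CC1=CC[C@@H]2[C@@](C)(C=O)[C@@H](OCc3ccc4ccccc4c3)C=C[C@@]2(C)[C@@H]1CO[Si](C(C)C)(C(C)C)C(C)C
F3 | step 11 | trifluoromethanesulfonate of 15 | CC1=CC[C@@H]2C(C)(C)[C@@H](OCc3ccc4ccccc4c3)C=C[C@@]2(C)[C@@H]1COS(=O)(=O)C(F)(F)F
F4 | step 5 | racemic (5E,7E,9E)-5,7-dimethyl-10-(naphthalen-2-ylmethoxy)deca-1,5,7,9-tetraen-4-ol | C=CCC(O)/C(C)=C/C(C)=C/C=C/OCc1ccc2ccccc2c1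
F5 | step 5 | (4R)-acetate of the carbinol | C=CC[C@@H](OC(C)=O)/C(C)=C/C(C)=C/C=C/OCc1ccc2ccccc2c1
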